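**Retrosynthetic overview**

1. The dihydrofuran ring is the only ring made, and it is made last: acid strips six MOM ethers from open-chain precursor 14 and closes O1–C2 onto a para-quinone methide, trans to the existing C-3 centre.
2. The key C3–C3a bond of 14 comes from a stereoconvergent nickel-catalysed radical cross-coupling of racemic benzylic bromide 11 with arylzinc 13; the ligand sets C-3.
3. Both coupling partners are made from one stilbene, 10: bromo-methoxylation gives 11, and metalation between the two MOM ethers gives 13, which fixes the position of the new bond on the resorcinol ring.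
4. Stilbene 10 comes from a Heck coupling of aryl bromide 9 (from catechol) with styrene 5 (from resorcinol by C–H borylation and vinylation).
5. All three benzene rings are bought as resorcinol or catechol; no carbocycle is constructed.

Assumption: the facial preference of the NiBr2·diglyme/Ph-BOX catalyst on this new substrate cannot be predicted from precedent; the route is written with the enantiomer of the ligand that gives (R) at C-3, which is identified from the first run.

The target is (2R,3R), trans. Benzofuran numbering (C-2, C-3, C-3a) is used for the corresponding carbons of open-chain intermediates.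

**Route**

Step 1
Reactants: 1 resorcinol
Product: 2 1,3-bis(methoxymethoxy)benzene
Conditions: NaH (2.4 equiv), MOMCl (2.4 equiv), DMF, 0 °C to rt
Reagents that add atoms: chloromethyl methyl ether (MOMCl), COCCl
Why: Williamson O-alkylation of both phenoxides; MOM is chosen because it later directs metalation and is removed by the acid of the last step.

Step 2
Reactants: 2 1,3-bis(methoxymethoxy)benzene
Product: 3 2-[3,5-bis(methoxymethoxy)phenyl]-4,4,5,5-tetramethyl-1,3,2-dioxaborolane
Conditions: [Ir(OMe)(cod)]2 (1.5 mol %), 4,4'-di-tert-butyl-2,2'-bipyridine (3 mol %), B2pin2 (0.55 equiv), THF, 80 °C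
Reagents that add atoms: bis(pinacolato)diboron, CC1(C)OB(OC1(C)C)B1OC(C)(C)C(C)(C)O1
Why: iridium-catalysed aromatic C–H borylation is sterically controlled, and C-5 is the only C–H without an ortho substituent.

Step 3
Reactants: 3 arylboronate; 4 vinyl bromide
Product: 5 1-ethenyl-3,5-bis(methoxymethoxy)benzene
Conditions: Pd(PPh3)4 (3 mol %), K2CO3 (3 equiv), vinyl bromide (1 M in THF, 3 equiv), THF/H2O 5:1, 65 °C, sealed tube
Reagents that add atoms: none
Why: Suzuki–Miyaura coupling of an arylboronate with a vinyl halide; MOM ethers are stable to aqueous base.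

Step 4
Reactants: 6 catechol
Product: 7 guaiacol (2-methoxyphenol)
Conditions: MeI (1.0 equiv), K2CO3 (1.0 equiv), acetone, reflux; distil from catechol and veratrole
Reagents that add atoms: iodomethane, CI
Why: Williamson mono-O-methylation held at one equivalent; it is statistical, so guaiacol is separated from unreacted catechol and veratrole by distillation.

Step 5
Reactants: 7 guaiacol
Product: 8 4-bromo-2-methoxyphenol
Conditions: NBS (1.0 equiv), MeCN, 0 °C
Reagents that add atoms: N-bromosuccinimide, O=C1CCC(=O)N1Br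
Why: electrophilic aromatic bromination goes para to the free hydroxyl, the stronger director.

Step 6
Reactants: 8 4-bromo-2-methoxyphenol
Product: 9 4-bromo-2-methoxy-1-(methoxymethoxy)benzene
Conditions: NaH (1.2 equiv), MOMCl (1.2 equiv), THF/DMF, 0 °C to rt
Reagents that add atoms: chloromethyl methyl ether (MOMCl), COCCl
Why: Williamson O-alkylation (MOM protection) of the phenol.

Step 7
Reactants: 9 aryl bromide; 5 styrene
Product: 10 (E)-stilbene (tris-MOM ether of isorhapontigenin)
Conditions: Pd(OAc)2 (3 mol %), P(o-tol)3 (6 mol %), K2CO3 (2 equiv), n-Bu4NBr (1 equiv), DMF, 110 °C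
Reagents that add atoms: none
Why: Mizoroki–Heck coupling; syn insertion followed by syn β-hydride elimination gives the (E)-alkene.

Step 8
Reactants: 10 (E)-stilbene
Product: 11 racemic anti bromo methyl ether (Br on the carbon bearing the 3,5-dioxygenated ring; OMe on the carbon bearing the guaiacyl ring)
Conditions: NBS (1.05 equiv), MeOH/CH2Cl2 1:1, NaHCO3, −20 °C, dark
Reagents that add atoms: N-bromosuccinimide, O=C1CCC(=O)N1Br; methanol, CO
Why: bromoalkoxylation of the alkene (anti addition); methanol opens the bromonium ion at the carbon stabilised by the para-oxygenated ring, so bromine ends up on the future C-3, and the relative configuration is irrelevant because both centres are reset later.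

Step 9
Reactants: 10 (E)-stilbene (1.6 equiv, source of the nucleophile); 11 bromo methyl ether (1.0 equiv)
Product: 14 (1R)-configured open-chain hexakis-MOM coupling product (full name in the compound list), via aryllithium 12 (not isolated), via arylzinc chloride 13 (not isolated)
Conditions: 10, ZnCl2·2LiCl (1.9 equiv), THF, −78 °C, then lithium 2,2,6,6-tetramethylpiperidide (1.8 equiv), −78 to −20 °C; then 11, NiBr2·diglyme (10 mol %), Ph-BOX [2,2'-(propane-2,2-diyl)bis(4-phenyl-4,5-dihydrooxazole)] (13 mol %, used as whichever enantiomer delivers (1R)-14), THF/CH2Cl2, −40 °C, 48 h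
Reagents that add atoms: lithium 2,2,6,6-tetramethylpiperidide, [Li]N1C(C)(C)CCCC1(C)C; zinc chloride, Cl[Zn]Cl
Why: Proposed new method: a stereoconvergent nickel-catalysed radical Negishi arylation in which lithium 2,2,6,6-tetramethylpiperidide, a non-nucleophilic base that leaves the stilbene alone, metalates 10 only between the two MOM ethers to give 12, ZnCl2 traps it at once as 13 (so neither metal is left in 14), monovalent nickel abstracts bromine from both enantiomers of 11 to give one planar benzylic radical at C-3, the chiral aryl–nickel complex formed from 13 captures it, and reductive elimination from trivalent nickel forms C3–C3a with C-3 fixed by the ligand while the neighbouring methoxy-bearing centre stays a mixture that step 10 erases; the closest known reaction is the NiBr2·diglyme/bis(oxazoline)-catalysed enantioconvergent Negishi arylation of racemic secondary benzylic halides and mesylates to 1,1-diarylalkanes, from which this case differs by the two ortho alkoxy groups on the arylzinc and the β-methoxy branch of the bromide.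

Step 10
Reactants: 14 open-chain coupling product
Product: 17 target (2R,3R), via hexaphenol methyl ether 15 (not isolated), via quinone methide 16 (not isolated)
Conditions: HCl (1.25 M in MeOH)/THF 1:1, 0.01 M, 0 to 35 °C, argon, dark; NaHCO3 quench
Reagents that add atoms: none
Why: acid-catalysed acetal exchange removes the six MOM groups, the benzylic methyl ether of 15 ionises to para-quinone methide 16, and a flanking phenol closes the ring by intramolecular oxa-1,6-addition anti to the C-3 aryl group, so C-2 is set trans (R) by the C-3 centre whatever its configuration was in 14.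

**Compound list**

1 | resorcinol (benzene-1,3-diol) | Oc1cccc(O)c1 | starting material
2 | 1,3-bis(methoxymethoxy)benzene | COCOc1cccc(OCOC)c1 | intermediate
3 | 2-[3,5-bis(methoxymethoxy)phenyl]-4,4,5,5-tetramethyl-1,3,2-dioxaborolane | COCOc1cc(OCOC)cc(c1)B1OC(C)(C)C(C)(C)O1 | intermediate
4 | vinyl bromide (bromoethene) | C=CBr | starting material
5 | 1-ethenyl-3,5-bis(methoxymethoxy)benzene | C=Cc1cc(OCOC)cc(OCOC)c1 | intermediate
6 | catechol (benzene-1,2-diol) | Oc1ccccc1O | starting material
7 | guaiacol (2-methoxyphenol) | COc1ccccc1O | intermediate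
8 | 4-bromo-2-methoxyphenol | COc1cc(Br)ccc1O | intermediate
9 | 4-bromo-2-methoxy-1-(methoxymethoxy)benzene | COCOc1ccc(Br)cc1OC | intermediate
10 | 1-[(E)-2-[3-methoxy-4-(methoxymethoxy)phenyl]ethenyl]-3,5-bis(methoxymethoxy)benzene | COCOc1ccc(/C=C/c2cc(OCOC)cc(OCOC)c2)cc1OC | intermediate
11 | rac-4-[(1S,2R)-2-bromo-2-[3,5-bis(methoxymethoxy)phenyl]-1-methoxyethyl]-2-methoxy-1-(methoxymethoxy)benzene (anti adduct; one enantiomer drawn) | COCOc1ccc(cc1OC)[C@H](OC)[C@H](Br)c1cc(OCOC)cc(OCOC)c1 | intermediate
12 | [2,6-bis(methoxymethoxy)-4-[(E)-2-[3-methoxy-4-(methoxymethoxy)phenyl]ethenyl]phenyl]lithium | COCOc1ccc(/C=C/c2cc(OCOC)c([Li])c(OCOC)c2)cc1OC | intermediate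
13 | [2,6-bis(methoxymethoxy)-4-[(E)-2-[3-methoxy-4-(methoxymethoxy)phenyl]ethenyl]phenyl]zinc chloride | COCOc1ccc(/C=C/c2cc(OCOC)c([Zn]Cl)c(OCOC)c2)cc1OC | intermediate
14 | 2-[(1R)-1-[3,5-bis(methoxymethoxy)phenyl]-2-methoxy-2-[3-methoxy-4-(methoxymethoxy)phenyl]ethyl]-1,3-bis(methoxymethoxy)-5-[(E)-2-[3-methoxy-4-(methoxymethoxy)phenyl]ethenyl]benzene (both epimers at the methoxy-bearing carbon) | COCOc1ccc(/C=C/c2cc(OCOC)c(c(OCOC)c2)[C@@H](c2cc(OCOC)cc(OCOC)c2)C(OC)c2ccc(OCOC)c(OC)c2)cc1OC | intermediate
15 | 2-[(1R)-1-(3,5-dihydroxyphenyl)-2-(4-hydroxy-3-methoxyphenyl)-2-methoxyethyl]-5-[(E)-2-(4-hydroxy-3-methoxyphenyl)ethenyl]benzene-1,3-diol | COc1cc(/C=C/c2cc(O)c(c(O)c2)[C@@H](c2cc(O)cc(O)c2)C(OC)c2ccc(O)c(OC)c2)ccc1O | intermediate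
16 | 4-[(2R)-2-(3,5-dihydroxyphenyl)-2-[2,6-dihydroxy-4-[(E)-2-(4-hydroxy-3-methoxyphenyl)ethenyl]phenyl]ethylidene]-2-methoxycyclohexa-2,5-dien-1-one | COC1=CC(C=CC1=O)=C[C@H](c1cc(O)cc(O)c1)c1c(O)cc(/C=C/c2ccc(O)c(OC)c2)cc1O | intermediate
17 | 5-[(2R,3R)-4-hydroxy-2-(4-hydroxy-3-methoxyphenyl)-6-[(E)-2-(4-hydroxy-3-methoxyphenyl)ethenyl]-2,3-dihydro-1-benzofuran-3-yl]benzene-1,3-diol | COc1cc(/C=C/c2cc(O)c3c(c2)O[C@@H](c2ccc(O)c(OC)c2)[C@@H]3c2cc(O)cc(O)c2)ccc1O | target

**Step count and risk**

Total steps: 10. Longest linear sequence: 7 (steps 1, 2, 3, 7, 8, 9, 10 from resorcinol; the catechol branch, steps 4, 5, 6, 7, 8, 9, 10, is equally long).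

Steps most likely to fail, each with a fallback:

Step 9. The hindered arylzinc may not couple at nickel, the alkylnickel intermediate may lose methoxide and return stilbene, or the ee at C-3 may be low. The fallback sets out from 11 and 13, forms the same C3–C3a bond by a radical chain arylation of an enolate, and sets the stereocentre in a separate step. Arylzinc 13 is quenched with iodine to give aryl iodide F1. Bromo ether 11 is treated with KOt-Bu (THF, 0 °C; anti elimination of HBr) to give enol ether F2, which dilute aqueous oxalic acid hydrolyses to deoxybenzoin-type ketone F3. The potassium enolate of F3 and F1 are then joined by radical-nucleophilic aromatic substitution (SRN1; KOt-Bu, DMSO, FeBr2 as initiator, 25 °C, in the dark so the stilbene does not isomerise): the aryl radical from F1 attacks the enolate carbon and gives racemic, configurationally labile triaryl ketone F4. Asymmetric hydrogenation with dynamic kinetic resolution (RuCl2[(S)-xylbinap][(S)-daipen], KOt-Bu, i-PrOH, H2 8 atm; reduces C=O and not the stilbene C=C; the enantiomer of the catalyst is chosen by experiment) gives alcohol F5 with (R) at the triaryl carbon. Acid as in step 10 removes the MOM groups to give hexaphenol alcohol F6, whose benzylic alcohol ionises to the same quinone methide; the fallback comes back to the route at 16, which closes to 17 in the same flask.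

Step 8. NBS may brominate the electron-rich resorcinol ring instead of the alkene. The fallback sets out from 10. Dimethyldioxirane (acetone, −20 °C) gives trans-epoxide F7; methanol with pyridinium p-toluenesulfonate opens it at the carbon next to the para-oxygenated ring to give methoxy alcohol F8; Appel bromination (CBr4, PPh3, CH2Cl2, 0 °C) then gives the bromide as a mixture of diastereomers, which does not matter because step 9 passes through the radical. The fallback comes back to the route at 11.

Step 10. Protic acid may erode the ee at C-3 by loss of H-3 from the cation, or rearrange the product. The fallback sets out from 14 and cyclises before deprotecting. BF3·OEt2 (CH2Cl2, −78 °C) ionises the benzylic methyl ether; a flanking MOM-ether oxygen closes the ring and loses its methoxymethyl group, giving penta-MOM dihydrobenzofuran F9 at a temperature where elimination is slow. ZnBr2 and propane-1-thiol (CH2Cl2, 0 °C, minutes) then remove the five remaining MOM groups, and the fallback comes back to the route at 17.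

**Further compounds**

F1 | step 9 | 2-iodo-1,3-bis(methoxymethoxy)-5-[(E)-2-[3-methoxy-4-(methoxymethoxy)phenyl]ethenyl]benzene | COCOc1ccc(/C=C/c2cc(OCOC)c(I)c(OCOC)c2)cc1OC
F2 | step 9 | 1-[(E)-2-methoxy-2-[3-methoxy-4-(methoxymethoxy)phenyl]ethenyl]-3,5-bis(methoxymethoxy)benzene | CO/C(c1ccc(OCOC)c(OC)c1)=C/c1cc(OCOC)cc(OCOC)c1
F3 | step 9 | 2-[3,5-bis(methoxymethoxy)phenyl]-1-[3-methoxy-4-(methoxymethoxy)phenyl]ethan-1-one | COCOc1ccc(cc1OC)C(=O)Cc1cc(OCOC)cc(OCOC)c1
F4 | step 9 | rac-2-[3,5-bis(methoxymethoxy)phenyl]-2-[2,6-bis(methoxymethoxy)-4-[(E)-2-[3-methoxy-4-(methoxymethoxy)phenyl]ethenyl]phenyl]-1-[3-methoxy-4-(methoxymethoxy)phenyl]ethan-1-one | COCOc1ccc(cc1OC)C(=O)C(c1cc(OCOC)cc(OCOC)c1)c1c(OCOC)cc(/C=C/c2ccc(OCOC)c(OC)c2)cc1OCOC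
F5 | step 9 | (2R)-2-[3,5-bis(methoxymethoxy)phenyl]-2-[2,6-bis(methoxymethoxy)-4-[(E)-2-[3-methoxy-4-(methoxymethoxy)phenyl]ethenyl]phenyl]-1-[3-methoxy-4-(methoxymethoxy)phenyl]ethan-1-ol (carbinol configuration set by the catalyst and lost later) | COCOc1ccc(/C=C/c2cc(OCOC)c(c(OCOC)c2)[C@@H](c2cc(OCOC)cc(OCOC)c2)C(O)c2ccc(OCOC)c(OC)c2)cc1OC
F6 | step 9 | 2-[(1R)-1-(3,5-dihydroxyphenyl)-2-hydroxy-2-(4-hydroxy-3-methoxyphenyl)ethyl]-5-[(E)-2-(4-hydroxy-3-methoxyphenyl)ethenyl]benzene-1,3-diol | COc1cc(/C=C/c2cc(O)c(c(O)c2)[C@@H](c2cc(O)cc(O)c2)C(O)c2ccc(O)c(OC)c2)ccc1O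
F7 | step 8 | rac-trans-2-[3,5-bis(methoxymethoxy)phenyl]-3-[3-methoxy-4-(methoxymethoxy)phenyl]oxirane | COCOc1ccc(cc1OC)[C@H]1O[C@@H]1c1cc(OCOC)cc(OCOC)c1
F8 | step 8 | 1-[3,5-bis(methoxymethoxy)phenyl]-2-methoxy-2-[3-methoxy-4-(methoxymethoxy)phenyl]ethan-1-ol (racemic, diastereomer mixture) | COCOc1ccc(cc1OC)C(OC)C(O)c1cc(OCOC)cc(OCOC)c1
F9 | step 10 | (2R,3R)-3-[3,5-bis(methoxymethoxy)phenyl]-4-(methoxymethoxy)-2-[3-methoxy-4-(methoxymethoxy)phenyl]-6-[(E)-2-[3-methoxy-4-(methoxymethoxy)phenyl]ethenyl]-2,3-dihydro-1-benzofuran | COCOc1ccc(/C=C/c2cc(OCOC)c3c(c2)O[C@@H](c2ccc(OCOC)c(OC)c2)[C@@H]3c2cc(OCOC)cc(OCOC)c2)cc1OC
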